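**Retrosynthetic overview**
1. The pyranone C ring and the C3–aryl bond are made together in the last step: radical (photoredox Meerwein) C–H arylation/annulation of an o-hydroxyaryl enaminone with 2,4,5-trimethoxybenzenediazonium. This avoids a 3-halochromone/boronic acid pair and a deoxybenzoin.
2. The enaminone comes from 3-prenylpaeonol and a C1 amide acetal.
3. The C8 prenyl group is set by an aromatic Claisen relay: the chelated 2-OH of paeonol carries a 1,1-dimethylallyl group that can migrate only to C3 (the future C8).
4. The tertiary allyl ether comes from paeonol and a tertiary allylic carbonate by Pd π-allyl O-alkylation.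
5. Ring order: A and B rings are bought (paeonol, 2,4,5-trimethoxyaniline); the C ring is closed last.

Assumption: the target has no stereocentre and no stereogenic double bond (the prenyl alkene carries two identical methyls), so "single enantiomer" is moot and the route delivers the one achiral compound.

**Step 1**
Reactants: 1 2-methylbut-3-en-2-ol
Product: 3 methyl (2-methylbut-3-en-2-yl) carbonate, via lithium 2-methylbut-3-en-2-olate 2 (not isolated)
Conditions: n-BuLi (1.05 equiv), THF, −78 → 0 °C; then ClCO2Me, 0 °C → rt
Reagents that add atoms: methyl chloroformate, COC(=O)Cl; n-butyllithium, [Li]CCCC (its Li ends up only in intermediate 2)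
Why: O-acylation of a lithium alkoxide (carbonate formation) works because the hindered tertiary allylic alcohol, once deprotonated by n-BuLi, is acylated cleanly by the chloroformate where amine-base acylation would be slow.

**Step 2**
Reactants: 3 methyl (2-methylbut-3-en-2-yl) carbonate; 4 paeonol [1-(2-hydroxy-4-methoxyphenyl)ethan-1-one]
Product: 5 1-[4-methoxy-2-(2-methylbut-3-en-2-yloxy)phenyl]ethan-1-one
Conditions: Pd(PPh3)4 (3 mol %), 3 (1.5 equiv), degassed THF, 0 °C → rt; silica filtration to remove Pd
Reagents that add atoms: none
Why: Tsuji–Trost O-allylation, in which Pd(0) ionises the carbonate to a 1,1-dimethyl-π-allyl complex with loss of CO2 and methoxide, the methoxide deprotonates the phenol, and the phenoxide attacks the more substituted allyl terminus under kinetic control to give the tertiary (reverse-prenyl) ether without added base.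

**Step 3**
Reactants: 5 1-[4-methoxy-2-(2-methylbut-3-en-2-yloxy)phenyl]ethan-1-one
Product: 7 1-[2-hydroxy-4-methoxy-3-(3-methylbut-2-en-1-yl)phenyl]ethan-1-one (3-prenylpaeonol), via Claisen dienone 6 (not isolated)
Conditions: PhNEt2, 130 °C, sealed tube, Ar
Reagents that add atoms: none
Why: Aromatic Claisen rearrangement ([3,3]-sigmatropic), in which the allyl unit can be delivered only to C3 (the single unsubstituted ortho position), allyl inversion turns the reverse-prenyl ether into a normal prenyl group, and tautomerisation of dienone 6 to the acetyl-chelated phenol removes its transient stereocentre.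

**Step 4**
Reactants: 7 1-[2-hydroxy-4-methoxy-3-(3-methylbut-2-en-1-yl)phenyl]ethan-1-one
Product: 8 (E)-3-(dimethylamino)-1-[2-hydroxy-4-methoxy-3-(3-methylbut-2-en-1-yl)phenyl]prop-2-en-1-one
Conditions: DMF-DMA (2 equiv), toluene, 90 °C
Reagents that add atoms: N,N-dimethylformamide dimethyl acetal, COC(OC)N(C)C
Why: Enaminone formation (condensation of a methyl ketone with an amide acetal) occurs at the acetyl CH3 with loss of two MeOH to give the E-enaminone, while the chelated phenol and the prenyl alkene are inert.

**Step 5**
Reactants: 9 2,4,5-trimethoxyaniline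
Product: 10 2,4,5-trimethoxybenzenediazonium tetrafluoroborate
Conditions: t-BuONO (1.2 equiv), 48% aq HBF4 (2 equiv), EtOH, 0 °C; precipitate with Et2O, use fresh
Reagents that add atoms: tert-butyl nitrite, CC(C)(C)ON=O; tetrafluoroboric acid, [H+].F[B-](F)(F)F
Why: Diazotisation of the anilinium by the alkyl nitrite gives an electron-rich and therefore comparatively stable arenediazonium tetrafluoroborate that precipitates from ether.

**Step 6**
Reactants: 8 (E)-3-(dimethylamino)-1-[2-hydroxy-4-methoxy-3-(3-methylbut-2-en-1-yl)phenyl]prop-2-en-1-one; 10 2,4,5-trimethoxybenzenediazonium tetrafluoroborate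
Product: 13 prebarbigerone [7-methoxy-8-(3-methylbut-2-en-1-yl)-3-(2,4,5-trimethoxyphenyl)-4H-chromen-4-one], via alpha-aryl iminium tetrafluoroborate 11 (not isolated), via cyclic aminal 12 (not isolated)
Conditions: eosin Y (2 mol %), 10 (1.5 equiv, added in portions), rigorously degassed DMSO, green LEDs (530 nm), 25 °C, Ar; aq NaHCO3 work-up
Reagents that add atoms: none
Why: Photoredox Meerwein C–H arylation with domino chromone annulation, in which excited eosin Y reduces 10 to the 2,4,5-trimethoxyphenyl radical (loss of N2), the radical adds to the nucleophilic α-carbon of the enaminone, the resulting α-amino radical is oxidised (by the dye radical cation or by chain transfer to 10) to iminium 11, the chelated phenol closes onto the iminium carbon to aminal 12, and loss of dimethylamine gives the pyranone with no stereocentre remaining.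

**Compound list**
1 | 2-methylbut-3-en-2-ol | CC(C)(O)C=C | starting material
2 | lithium 2-methylbut-3-en-2-olate | [Li+].[O-]C(C)(C)C=C | intermediate
3 | methyl (2-methylbut-3-en-2-yl) carbonate | COC(=O)OC(C)(C)C=C | intermediate
4 | paeonol, 1-(2-hydroxy-4-methoxyphenyl)ethan-1-one | CC(=O)c1ccc(OC)cc1O | starting material
5 | 1-[4-methoxy-2-(2-methylbut-3-en-2-yloxy)phenyl]ethan-1-one | CC(=O)c1ccc(OC)cc1OC(C)(C)C=C | intermediate
6 | 2-acetyl-5-methoxy-6-(3-methylbut-2-en-1-yl)cyclohexa-2,4-dien-1-one (racemic, transient) | CC(=O)C1=CC=C(OC)C(CC=C(C)C)C1=O | intermediate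
7 | 1-[2-hydroxy-4-methoxy-3-(3-methylbut-2-en-1-yl)phenyl]ethan-1-one | CC(=O)c1ccc(OC)c(CC=C(C)C)c1O | intermediate
8 | (E)-3-(dimethylamino)-1-[2-hydroxy-4-methoxy-3-(3-methylbut-2-en-1-yl)phenyl]prop-2-en-1-one | CN(C)/C=C/C(=O)c1ccc(OC)c(CC=C(C)C)c1O | intermediate
9 | 2,4,5-trimethoxyaniline | COc1cc(OC)c(N)cc1OC | starting material
10 | 2,4,5-trimethoxybenzenediazonium tetrafluoroborate | COc1cc(OC)c([N+]#N)cc1OC.F[B-](F)(F)F | intermediate
11 | N-[3-(2-hydroxy-4-methoxy-3-prenylphenyl)-3-oxo-2-(2,4,5-trimethoxyphenyl)propylidene]-N-methylmethanaminium tetrafluoroborate (racemic, transient) | C[N+](C)=CC(C(=O)c1ccc(OC)c(CC=C(C)C)c1O)c1cc(OC)c(OC)cc1OC.F[B-](F)(F)F | intermediate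
12 | 2-(dimethylamino)-7-methoxy-8-(3-methylbut-2-en-1-yl)-3-(2,4,5-trimethoxyphenyl)chroman-4-one (diastereomer mixture, transient) | CN(C)C1Oc2c(CC=C(C)C)c(OC)ccc2C(=O)C1c1cc(OC)c(OC)cc1OC | intermediate
13 | prebarbigerone, 7-methoxy-8-(3-methylbut-2-en-1-yl)-3-(2,4,5-trimethoxyphenyl)-4H-chromen-4-one | COc1cc(OC)c(-c2coc3c(CC=C(C)C)c(OC)ccc3c2=O)cc1OC | target

**Totals**
Total step count: 6.
Longest linear sequence: 5 steps (1 → 3 → 5 → 7 → 8 → 13, i.e. steps 1, 2, 3, 4 and 6); step 5 is a one-step side branch.

**Three steps most likely to fail, with fallbacks**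

Step 2. The phenol is chelated to the ortho acetyl group and must attack a tertiary π-allyl terminus, so conversion may be poor or the product may drift to the linear O-prenyl ether. The fallback is a propargylation/semi-hydrogenation approach. It sets out from 4, which is alkylated with 3-chloro-3-methylbut-1-yne (K2CO3, KI, CuI cat., acetone, 55 °C; copper-assisted propargylic substitution that tolerates hindered phenols) to give 1-[4-methoxy-2-(2-methylbut-3-yn-2-yloxy)phenyl]ethan-1-one F1. The terminal alkyne is then semi-hydrogenated (H2, Lindlar catalyst, quinoline, EtOAc, rt), and the fallback comes back to the route at 5.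

Step 3. The tertiary allyl ether may ionise to paeonol and isoprene, or migrate through the acetyl-bearing ortho carbon to the para position. The fallback replaces the O→C relay by direct ortho C-prenylation. It sets out from 4, which is converted with NaH in toluene to sodium 2-acetyl-5-methoxyphenolate F2. This tight ion pair is treated with prenyl bromide (rt → 60 °C); in the non-polar medium the sodium-chelated phenolate is alkylated on carbon at C3, its only free ortho position. After chromatographic removal of O-prenyl ether the fallback comes back to the route at 7, bypassing 3, 5 and 6.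

Step 6. Possible failures are azo coupling of the diazonium salt at the enaminone carbon, aryl-radical addition to the prenyl alkene, and dye-sensitised ene oxygenation of the prenyl group if oxygen is present. The fallback is a two-step halogenative annulation and cross-coupling. It sets out from 8, which is cyclised with I2 (CHCl3, rt) to 3-iodo-7-methoxy-8-(3-methylbut-2-en-1-yl)-4H-chromen-4-one F3. This is coupled with (2,4,5-trimethoxyphenyl)boronic acid (Pd(dppf)Cl2, aq Na2CO3, DME, 80 °C), and the fallback comes back to the route at 13.

**Further compounds**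
F1 | step 2 | 1-[4-methoxy-2-(2-methylbut-3-yn-2-yloxy)phenyl]ethan-1-one | CC(=O)c1ccc(OC)cc1OC(C)(C)C#C
F2 | step 3 | sodium 2-acetyl-5-methoxyphenolate | CC(=O)c1ccc(OC)cc1[O-].[Na+]
F3 | step 6 | 3-iodo-7-methoxy-8-(3-methylbut-2-en-1-yl)-4H-chromen-4-one | COc1ccc2c(c1CC=C(C)C)occ(I)c2=O
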